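**Plan**

- Retrosynthetic cuts: the side chain at C5'–C6' (allylic bromide plus α-sulfonyl carbanion), the C6–O bond (from C6–B), and the three arene bonds C4a–C8a, C5–C6 and C7–C8.
- Enabling feature: the benzene ring C4a–C5–C6–C7–C8–C8a is fused to the pyran ring (O1, C2, C3, C4) only through C4a and C8a and carries H at C5 and C7, oxygen at C6 and CH3 at C8. It is therefore the sum of an ynol ether (C8a≡C8–CH3), a terminal alkyne (C4a≡C5H) and ethynylboronate (C6, C7), the first two held together by the O1–C2–C3–C4 tether.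
- Forward order, core: (R)-linalool is taken to the ynol-ether diyne 10 in six steps; one cyclotrimerisation then closes the pyran and benzene rings together; C–B is oxidised to C–OH and silylated.
- Forward order, chain: SeO2 oxidation of the E-methyl of the prenyl end, bromide, alkylation with hydroxy sulfone 23 (six steps from (R)-3-bromo-2-methylpropan-1-ol), desulfonylation, oxidation to the C9' ketone, desilylation.
- Stereochemistry: C2 (R) comes from (R)-linalool, whose C–O bond is never broken; C8' (S) comes from the bromo alcohol; the 3'E alkene is the linalool alkene, fixed by E-selective allylic oxidation.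

Key step: step 7

Remark: chroman numbering (O1, C2 … C8a) is used for the core and primed numbers for the side chain (C1' on C2, C3'=C4', C5', C6', C7', C8' methine, C9' carbonyl, C11'=C12'). The carbinol carbon C9' in 22–25 and the sulfonyl carbon C6' in 24 are carried as epimer mixtures, because steps 19 and 20 remove both centres. Compounds 1, 4, 11 and 17 are assumed to be purchased.

**Route**

Step 1
Reactants: 1 (R)-linalool
Product: 2 (3R)-3,7-dimethyloct-6-ene-1,3-diol
Conditions: 9-BBN (1.5 equiv), THF, 0 °C to rt; then NaOH, H2O2, 0 °C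
Reagents that add atoms: hydrogen peroxide, OO
Why: Anti-Markovnikov hydroboration–oxidation, in which 9-BBN takes the monosubstituted vinyl group and leaves the trisubstituted alkene and the quaternary carbinol centre alone.

Step 2
Reactants: 2 (3R)-3,7-dimethyloct-6-ene-1,3-diol
Product: 3 (3R)-3,7-dimethyl-1-(triisopropylsilyloxy)oct-6-en-3-ol
Conditions: TIPSCl (1.1 equiv), imidazole, DMF, 0 °C to rt
Reagents that add atoms: chlorotriisopropylsilane, CC(C)[Si](Cl)(C(C)C)C(C)C
Why: Selective silylation of the primary hydroxyl; the bulky TIPS group is chosen because it should not migrate to the tertiary alkoxide formed in step 3.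

Step 3
Reactants: 3 (3R)-3,7-dimethyl-1-(triisopropylsilyloxy)oct-6-en-3-ol, 4 trichloroethylene
Product: 7 {[(3R)-3,7-dimethyl-3-(prop-1-yn-1-yloxy)oct-6-en-1-yl]oxy}triisopropylsilane, via (E)-1,2-dichlorovinyl ether 5 (not isolated), via lithium alkynyl ether 6 (not isolated)
Conditions: KH (2 equiv), THF, 0 °C; 4, −50 °C to rt; n-BuLi (2.5 equiv), −78 to −40 °C; MeI, DMPU, −78 to 0 °C
Reagents that add atoms: iodomethane, CI
Why: One-pot ynol ether synthesis from trichloroethylene, in which the potassium alkoxide adds to dichloroacetylene formed in situ, n-BuLi turns the dichlorovinyl ether into the lithium alkoxyacetylide by elimination and Cl–Li exchange, and C-methylation gives the propynyl ether without touching the C–O bond of the stereocentre.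

Step 4
Reactants: 7 {[(3R)-3,7-dimethyl-3-(prop-1-yn-1-yloxy)oct-6-en-1-yl]oxy}triisopropylsilane
Product: 8 (3R)-3,7-dimethyl-3-(prop-1-yn-1-yloxy)oct-6-en-1-ol
Conditions: TBAF, THF, 0 °C to rt
Reagents that add atoms: none
Why: Fluoride-mediated desilylation, to which the ynol ether is inert; the work-up is kept cold and non-acidic because tertiary ynol ethers are sensitive to heat and acid.

Step 5
Reactants: 8 (3R)-3,7-dimethyl-3-(prop-1-yn-1-yloxy)oct-6-en-1-ol
Product: 9 (3R)-3,7-dimethyl-3-(prop-1-yn-1-yloxy)oct-6-en-1-yl 4-methylbenzenesulfonate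
Conditions: TsCl, Et3N, DMAP (cat.), CH2Cl2, 0 °C
Reagents that add atoms: 4-toluenesulfonyl chloride, Cc1ccc(cc1)S(=O)(=O)Cl
Why: Sulfonylation of a primary alcohol under basic conditions, which spare the ynol ether.

Step 6
Reactants: 9 (3R)-3,7-dimethyl-3-(prop-1-yn-1-yloxy)oct-6-en-1-yl 4-methylbenzenesulfonate
Product: 10 (5R)-5,9-dimethyl-5-(prop-1-yn-1-yloxy)dec-8-en-1-yne
Conditions: lithium acetylide–ethylenediamine complex, DMSO, 15–20 °C
Reagents that add atoms: lithium acetylide (ethylenediamine complex), [Li]C#C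
Why: SN2 alkylation of acetylide by an unhindered primary tosylate, which adds C4a and C5 two carbons away from the stereocentre.

Step 7
Reactants: 10 (5R)-5,9-dimethyl-5-(prop-1-yn-1-yloxy)dec-8-en-1-yne, 11 ethynylboronic acid pinacol ester
Product: 12 2-[(2R)-2,8-dimethyl-2-(4-methylpent-3-en-1-yl)chroman-6-yl]-4,4,5,5-tetramethyl-1,3,2-dioxaborolane
Conditions: Cp*RuCl(cod) (10 mol %), 11 (3 equiv), ClCH2CH2Cl, 0 °C to rt, 10 added over 4 h
Reagents that add atoms: none
Why: Proposed new method: Cp*RuCl (divalent ruthenium), once cod is displaced, binds both alkynes of 10 and couples them oxidatively at C4a and C8a to a bicyclic ruthenacycle (formally tetravalent ruthenium), into which 11 inserts before reductive elimination releases the arene; the closest known reaction type is the Cp*RuCl(cod)-catalysed [2+2+2] cycloaddition of tethered diynes with terminal alkynes and alkynylboronates, together with rhodium-catalysed cyclotrimerisations of heteroatom-substituted (ynamide-type) diynes, whereas an ynol-ether-tethered 1,7-diyne leading to a chroman has not been described. The pyran ring closes in the oxidative cyclisation by C4a–C8a bond formation across the O1–C2–C3–C4 tether, and the benzene ring closes by insertion of 11 (C5–C6) followed by reductive elimination (C7–C8). No stereocentre is created, and because the C2–O1 bond takes no part, the R configuration from linalool is carried over unchanged. The step needs boron at C6, meta to the C8 methyl: the boryl-bearing carbon of 11 is expected to bond to the unsubstituted C5 end of the metallacycle so that the pinacol boronate stays away from the methyl-bearing C8 end, the same meta preference that methyl-terminated diynes show with this catalyst. Slow addition of 10 to an excess of 11 should suppress diyne self-coupling, and keeping the mixture at or below room temperature should prevent retro-ene fragmentation of the tertiary ynol ether to methylketene before it cyclises.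

Step 8
Reactants: 12 2-[(2R)-2,8-dimethyl-2-(4-methylpent-3-en-1-yl)chroman-6-yl]-4,4,5,5-tetramethyl-1,3,2-dioxaborolane
Product: 13 (2R)-2,8-dimethyl-2-(4-methylpent-3-en-1-yl)chroman-6-ol
Conditions: H2O2, NaOH, THF/H2O, 0 °C
Reagents that add atoms: hydrogen peroxide, OO
Why: Oxidation of an arylboronate by 1,2-migration of the aryl group from boron to oxygen, which places the hydroxyl exactly at C6 and leaves the trisubstituted alkene alone.

Step 9
Reactants: 13 (2R)-2,8-dimethyl-2-(4-methylpent-3-en-1-yl)chroman-6-ol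
Product: 14 {[(2R)-2,8-dimethyl-2-(4-methylpent-3-en-1-yl)chroman-6-yl]oxy}triisopropylsilane
Conditions: TIPSCl, imidazole, DMF, rt
Reagents that add atoms: chlorotriisopropylsilane, CC(C)[Si](Cl)(C(C)C)C(C)C
Why: Silylation of the phenol, needed because the electron-rich chromanol would not survive the oxidations of steps 10 and 20; the aryl TIPS ether should also tolerate the methoxide formed in step 19.

Step 10
Reactants: 14 {[(2R)-2,8-dimethyl-2-(4-methylpent-3-en-1-yl)chroman-6-yl]oxy}triisopropylsilane
Product: 15 (2E)-5-[(2R)-2,8-dimethyl-6-(triisopropylsilyloxy)chroman-2-yl]-2-methylpent-2-en-1-ol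
Conditions: SeO2 (0.3 equiv), t-BuOOH (3 equiv), salicylic acid (cat.), CH2Cl2, 0 °C to rt; then NaBH4, MeOH, 0 °C
Reagents that add atoms: selenium dioxide, O=[Se]=O; tert-butyl hydroperoxide, CC(C)(C)OO
Why: Riley-type allylic oxidation (ene reaction then [2,3]-sigmatropic shift) with SeO2 reoxidised by t-BuOOH, which on a prenyl terminus oxidises the methyl trans to the chain and so fixes the 3'E geometry; the borohydride treatment returns any enal to 15.

Step 11
Reactants: 15 (2E)-5-[(2R)-2,8-dimethyl-6-(triisopropylsilyloxy)chroman-2-yl]-2-methylpent-2-en-1-ol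
Product: 16 {[(2R)-2-[(3E)-5-bromo-4-methylpent-3-en-1-yl]-2,8-dimethylchroman-6-yl]oxy}triisopropylsilane
Conditions: CBr4, PPh3, CH2Cl2, 0 °C
Reagents that add atoms: carbon tetrabromide, BrC(Br)(Br)Br
Why: Appel reaction, which converts a primary allylic alcohol into the bromide under neutral conditions without allylic transposition or loss of alkene geometry.

Step 12
Reactants: 17 (R)-3-bromo-2-methylpropan-1-ol
Product: 18 (R)-(3-bromo-2-methylpropoxy)(tert-butyl)dimethylsilane
Conditions: TBSCl, imidazole, CH2Cl2, 0 °C to rt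
Reagents that add atoms: tert-butyldimethylsilyl chloride, CC(C)(C)[Si](C)(C)Cl
Why: Silylation of the primary alcohol, so that no alkoxide can close an oxetane or quench the carbanion in step 13.

Step 13
Reactants: 18 (R)-(3-bromo-2-methylpropoxy)(tert-butyl)dimethylsilane
Product: 19 (S)-tert-butyldimethyl[2-methyl-4-(phenylsulfonyl)butoxy]silane
Conditions: PhSO2CH3 (3 equiv), n-BuLi (3 equiv), THF/DMPU, −78 °C to rt
Reagents that add atoms: methyl phenyl sulfone, CS(=O)(=O)c1ccccc1
Why: SN2 alkylation of lithiated methyl phenyl sulfone (in excess, to suppress double alkylation) by the primary bromide, in which the bromide carbon becomes C7' and the sulfone methyl becomes C6', while the methyl-bearing centre one carbon away is unaffected (the descriptor changes by priority only).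

Step 14
Reactants: 19 (S)-tert-butyldimethyl[2-methyl-4-(phenylsulfonyl)butoxy]silane
Product: 20 (S)-2-methyl-4-(phenylsulfonyl)butan-1-ol
Conditions: camphorsulfonic acid (cat.), MeOH, rt
Reagents that add atoms: none
Why: Acid-catalysed methanolysis of a primary TBS ether, to which the sulfone is inert.

Step 15
Reactants: 20 (S)-2-methyl-4-(phenylsulfonyl)butan-1-ol
Product: 21 (S)-2-methyl-4-(phenylsulfonyl)butanal
Conditions: Dess–Martin periodinane, CH2Cl2, 0 °C to rt; used at once
Reagents that add atoms: none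
Why: Dess–Martin oxidation, which gives α-branched aldehydes without epimerisation when the product is used directly.

Step 16
Reactants: 21 (S)-2-methyl-4-(phenylsulfonyl)butanal
Product: 22 (5S)-5-methyl-7-(phenylsulfonyl)hept-1-en-4-ol (both C4 epimers)
Conditions: allylmagnesium bromide (1.1 equiv), THF, −78 °C; aq. NH4Cl
Reagents that add atoms: allylmagnesium bromide, C=CC[Mg]Br
Why: Grignard addition to the aldehyde, which at −78 °C is far faster than deprotonation next to the sulfone; the new carbinol centre (C9') forms unselectively, which is accepted because step 20 oxidises it.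

Step 17
Reactants: 22 (5S)-5-methyl-7-(phenylsulfonyl)hept-1-en-4-ol (both C4 epimers)
Product: 23 (6S)-2,6-dimethyl-8-(phenylsulfonyl)oct-2-en-5-ol (both C5 epimers)
Conditions: second-generation Grubbs catalyst RuCl2(=CHPh)(PCy3)(H2IMes) (5 mol %), 2-methylbut-2-ene (excess), CH2Cl2, 40 °C
Reagents that add atoms: 2-methylbut-2-ene, CC=C(C)C
Why: Olefin cross-metathesis with 2-methylbut-2-ene, the standard way to turn an allyl into a prenyl group (direct addition of a prenyl metal would react through its γ-carbon and give the branched isomer).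

Step 18
Reactants: 16 {[(2R)-2-[(3E)-5-bromo-4-methylpent-3-en-1-yl]-2,8-dimethylchroman-6-yl]oxy}triisopropylsilane, 23 (6S)-2,6-dimethyl-8-(phenylsulfonyl)oct-2-en-5-ol (both C5 epimers)
Product: 24 (6S,10E)-13-[(2R)-2,8-dimethyl-6-(triisopropylsilyloxy)chroman-2-yl]-2,6,10-trimethyl-8-(phenylsulfonyl)trideca-2,10-dien-5-ol (epimers at the carbinol carbon C5 and the sulfonyl carbon C8)
Conditions: 23 (1.3 equiv), n-BuLi (2.6 equiv), THF, −78 °C; DMPU; 16, −78 to −30 °C
Reagents that add atoms: none
Why: Julia-type sulfone alkylation, in which the alkoxide/α-sulfonyl carbanion dianion of 23 attacks the primary allylic bromide at carbon in an SN2 reaction, joining the sulfonyl carbon C6' directly to the former CH2Br carbon C5' and keeping the E-alkene; the C6' centre forms unselectively and disappears in step 19.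

Step 19
Reactants: 24 (6S,10E)-13-[(2R)-2,8-dimethyl-6-(triisopropylsilyloxy)chroman-2-yl]-2,6,10-trimethyl-8-(phenylsulfonyl)trideca-2,10-dien-5-ol
Product: 25 (6S,10E)-13-[(2R)-2,8-dimethyl-6-(triisopropylsilyloxy)chroman-2-yl]-2,6,10-trimethyltrideca-2,10-dien-5-ol (both C5 epimers)
Conditions: sodium amalgam (6% Na in Hg), Na2HPO4, THF/MeOH, −20 °C
Reagents that add atoms: none
Why: Reductive desulfonylation of an alkyl phenyl sulfone by electron transfer from sodium amalgam in buffered methanol, conditions that should not reduce the isolated alkenes or cleave the aryl TIPS ether.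

Step 20
Reactants: 25 (6S,10E)-13-[(2R)-2,8-dimethyl-6-(triisopropylsilyloxy)chroman-2-yl]-2,6,10-trimethyltrideca-2,10-dien-5-ol
Product: 26 (6S,10E)-13-[(2R)-2,8-dimethyl-6-(triisopropylsilyloxy)chroman-2-yl]-2,6,10-trimethyltrideca-2,10-dien-5-one
Conditions: Dess–Martin periodinane, pyridine, CH2Cl2, 0 °C
Reagents that add atoms: none
Why: Dess–Martin oxidation of the homoallylic secondary alcohol under pyridine buffering, which should give the β,γ-unsaturated ketone without moving the C11'=C12' bond into conjugation or epimerising C8'; both carbinol epimers converge.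

Step 21
Reactants: 26 (6S,10E)-13-[(2R)-2,8-dimethyl-6-(triisopropylsilyloxy)chroman-2-yl]-2,6,10-trimethyltrideca-2,10-dien-5-one
Product: 27 CNP0280076.1, (6S,10E)-13-[(2R)-6-hydroxy-2,8-dimethylchroman-2-yl]-2,6,10-trimethyltrideca-2,10-dien-5-one
Conditions: TBAF, AcOH (1:1), THF, 0 °C
Reagents that add atoms: none
Why: Fluoride-mediated cleavage of the aryl silyl ether, buffered with acetic acid so that the medium stays near neutral and neither epimerises C8' nor conjugates the β,γ-enone.

**Compound list**

1 | (R)-linalool, (3R)-3,7-dimethylocta-1,6-dien-3-ol | CC(C)=CCC[C@](O)(C)C=C | starting material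
2 | (3R)-3,7-dimethyloct-6-ene-1,3-diol | CC(C)=CCC[C@](O)(C)CCO | intermediate
3 | (3R)-3,7-dimethyl-1-(triisopropylsilyloxy)oct-6-en-3-ol | CC(C)=CCC[C@](O)(C)CCO[Si](C(C)C)(C(C)C)C(C)C | intermediate
4 | trichloroethylene | ClC=C(Cl)Cl | starting material
5 | {[(3R)-3-{[(E)-1,2-dichlorovinyl]oxy}-3,7-dimethyloct-6-en-1-yl]oxy}triisopropylsilane | CC(C)=CCC[C@](O/C(Cl)=C\Cl)(C)CCO[Si](C(C)C)(C(C)C)C(C)C | intermediate (not isolated)
6 | lithium {[(3R)-3,7-dimethyl-1-(triisopropylsilyloxy)oct-6-en-3-yl]oxy}ethynide | CC(C)=CCC[C@](OC#C[Li])(C)CCO[Si](C(C)C)(C(C)C)C(C)C | intermediate (not isolated)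
7 | {[(3R)-3,7-dimethyl-3-(prop-1-yn-1-yloxy)oct-6-en-1-yl]oxy}triisopropylsilane | CC(C)=CCC[C@](OC#CC)(C)CCO[Si](C(C)C)(C(C)C)C(C)C | intermediate
8 | (3R)-3,7-dimethyl-3-(prop-1-yn-1-yloxy)oct-6-en-1-ol | CC(C)=CCC[C@](OC#CC)(C)CCO | intermediate
9 | (3R)-3,7-dimethyl-3-(prop-1-yn-1-yloxy)oct-6-en-1-yl 4-methylbenzenesulfonate | CC(C)=CCC[C@](OC#CC)(C)CCOS(=O)(=O)c1ccc(C)cc1 | intermediate
10 | (5R)-5,9-dimethyl-5-(prop-1-yn-1-yloxy)dec-8-en-1-yne | CC(C)=CCC[C@](OC#CC)(C)CCC#C | intermediate
11 | ethynylboronic acid pinacol ester, 2-ethynyl-4,4,5,5-tetramethyl-1,3,2-dioxaborolane | C#CB1OC(C)(C)C(C)(C)O1 | starting material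
12 | 2-[(2R)-2,8-dimethyl-2-(4-methylpent-3-en-1-yl)chroman-6-yl]-4,4,5,5-tetramethyl-1,3,2-dioxaborolane | CC(C)=CCC[C@]1(C)CCc2cc(B3OC(C)(C)C(C)(C)O3)cc(C)c2O1 | intermediate
13 | (2R)-2,8-dimethyl-2-(4-methylpent-3-en-1-yl)chroman-6-ol | CC(C)=CCC[C@]1(C)CCc2cc(O)cc(C)c2O1 | intermediate
14 | {[(2R)-2,8-dimethyl-2-(4-methylpent-3-en-1-yl)chroman-6-yl]oxy}triisopropylsilane | CC(C)=CCC[C@]1(C)CCc2cc(O[Si](C(C)C)(C(C)C)C(C)C)cc(C)c2O1 | intermediate
15 | (2E)-5-[(2R)-2,8-dimethyl-6-(triisopropylsilyloxy)chroman-2-yl]-2-methylpent-2-en-1-ol | OC/C(C)=C/CC[C@]1(C)CCc2cc(O[Si](C(C)C)(C(C)C)C(C)C)cc(C)c2O1 | intermediate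
16 | {[(2R)-2-[(3E)-5-bromo-4-methylpent-3-en-1-yl]-2,8-dimethylchroman-6-yl]oxy}triisopropylsilane | BrC/C(C)=C/CC[C@]1(C)CCc2cc(O[Si](C(C)C)(C(C)C)C(C)C)cc(C)c2O1 | intermediate
17 | (R)-3-bromo-2-methylpropan-1-ol | OC[C@@H](C)CBr | starting material
18 | (R)-(3-bromo-2-methylpropoxy)(tert-butyl)dimethylsilane | CC(C)(C)[Si](C)(C)OC[C@@H](C)CBr | intermediate
19 | (S)-tert-butyldimethyl[2-methyl-4-(phenylsulfonyl)butoxy]silane | CC(C)(C)[Si](C)(C)OC[C@@H](C)CCS(=O)(=O)c1ccccc1 | intermediate
20 | (S)-2-methyl-4-(phenylsulfonyl)butan-1-ol | OC[C@@H](C)CCS(=O)(=O)c1ccccc1 | intermediate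
21 | (S)-2-methyl-4-(phenylsulfonyl)butanal | O=C[C@@H](C)CCS(=O)(=O)c1ccccc1 | intermediate
22 | (5S)-5-methyl-7-(phenylsulfonyl)hept-1-en-4-ol, both C4 epimers | C=CCC(O)[C@@H](C)CCS(=O)(=O)c1ccccc1 | intermediate
23 | (6S)-2,6-dimethyl-8-(phenylsulfonyl)oct-2-en-5-ol, both C5 epimers | CC(C)=CCC(O)[C@@H](C)CCS(=O)(=O)c1ccccc1 | intermediate
24 | (6S,10E)-13-[(2R)-2,8-dimethyl-6-(triisopropylsilyloxy)chroman-2-yl]-2,6,10-trimethyl-8-(phenylsulfonyl)trideca-2,10-dien-5-ol, epimers at C5 and C8 | CC(C)=CCC(O)[C@@H](C)CC(S(=O)(=O)c1ccccc1)C/C(C)=C/CC[C@]1(C)CCc2cc(O[Si](C(C)C)(C(C)C)C(C)C)cc(C)c2O1 | intermediate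
25 | (6S,10E)-13-[(2R)-2,8-dimethyl-6-(triisopropylsilyloxy)chroman-2-yl]-2,6,10-trimethyltrideca-2,10-dien-5-ol, both C5 epimers | CC(C)=CCC(O)[C@@H](C)CCC/C(C)=C/CC[C@]1(C)CCc2cc(O[Si](C(C)C)(C(C)C)C(C)C)cc(C)c2O1 | intermediate
26 | (6S,10E)-13-[(2R)-2,8-dimethyl-6-(triisopropylsilyloxy)chroman-2-yl]-2,6,10-trimethyltrideca-2,10-dien-5-one | CC(C)=CCC(=O)[C@@H](C)CCC/C(C)=C/CC[C@]1(C)CCc2cc(O[Si](C(C)C)(C(C)C)C(C)C)cc(C)c2O1 | intermediate
27 | CNP0280076.1, (6S,10E)-13-[(2R)-6-hydroxy-2,8-dimethylchroman-2-yl]-2,6,10-trimethyltrideca-2,10-dien-5-one | CC(C)=CCC(=O)[C@@H](C)CCC/C(C)=C/CC[C@]1(C)CCc2cc(O)cc(C)c2O1 | target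

**Step count and risks**

Total step count: 21. Longest linear sequence: 15 steps (steps 1–11 and 18–21, from 1). The sulfone branch (steps 12–17, from 17) joins at step 18.

Steps most likely to fail:

1. Step 7 (the cyclotrimerisation). The diyne may dimerise or oligomerise faster than it takes up 11, the tertiary ynol ether may fragment by retro-ene reaction at the metal, or 11 may insert in the opposite sense and put boron at C7. The fallback buys the benzene ring instead of building it; it sets out from 1 and returns at 12. Hydroboration of 1 with 9-BBN (THF, 0 °C to rt) gives the B-alkyl-9-BBN adduct 9-[(3S)-3-hydroxy-3,7-dimethyloct-6-en-1-yl]-9-borabicyclo[3.3.1]nonane F1. F1 is coupled in the same flask with commercial 2-bromo-1-iodo-3-methylbenzene (PdCl2(dppf), K3PO4, THF/DMF/H2O, rt to 50 °C); this B-alkyl Suzuki–Miyaura coupling should take place at the C–I bond only and give (3R)-1-(2-bromo-3-methylphenyl)-3,7-dimethyloct-6-en-3-ol F2. Intramolecular Buchwald–Hartwig-type C–O coupling of the tertiary alcohol with the aryl bromide (Pd(OAc)2, 2-(di-tert-butylphosphino)-1,1'-binaphthyl, Cs2CO3, toluene, 80 °C) closes the pyran ring at O1–C8a without touching the C2–O bond and gives (2R)-2,8-dimethyl-2-(4-methylpent-3-en-1-yl)chroman F3. Iridium-catalysed C–H borylation of F3 ([Ir(OMe)(cod)]2, 4,4'-di-tert-butyl-2,2'-bipyridine, B2pin2, THF, 60 °C) should go to C6, the only aromatic C–H without an ortho substituent, and give 12.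

2. Step 3 (ynol ether formation). The hindered tertiary potassium alkoxide may add too slowly to dichloroacetylene, or the strongly basic medium may cause elimination of the tertiary ether, so that little propynyl ether is formed. The fallback builds the alkynyl ether carbons from a formate; it sets out from 3 and returns at 7. Formylation of 3 (acetic formic anhydride, pyridine, 0 °C to rt) gives (3R)-3,7-dimethyl-1-(triisopropylsilyloxy)oct-6-en-3-yl formate F4. Wittig-type dichloromethylenation of the formate (PPh3, CCl4, THF, 60 °C) gives {[(3R)-3-(2,2-dichlorovinyloxy)-3,7-dimethyloct-6-en-1-yl]oxy}triisopropylsilane F5. n-BuLi (2.2 equiv, THF, −78 °C) converts F5 by elimination and Cl–Li exchange into the same lithium alkynyl ether 6, which is methylated as in step 3 (MeI, DMPU) to 7.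

3. Step 10 (allylic oxidation). Conversion may stop early, the alcohol may be oxidised on to the enal, and the benzylic C4 position may be attacked, so that the yield of 15 is low. The fallback rebuilds the E-trisubstituted alkene by olefination; it sets out from 14 and returns at 15. Lemieux–Johnson cleavage of the only alkene of 14 (OsO4 (cat.), NaIO4, 2,6-lutidine, dioxane/H2O, rt) gives 3-[(2S)-2,8-dimethyl-6-(triisopropylsilyloxy)chroman-2-yl]propanal F6 (descriptor changed by priority only). Wittig reaction with the stabilised ylide ethyl 2-(triphenylphosphoranylidene)propanoate (CH2Cl2, rt) should give, E-selectively, ethyl (2E)-5-[(2R)-2,8-dimethyl-6-(triisopropylsilyloxy)chroman-2-yl]-2-methylpent-2-enoate F7. Reduction with i-Bu2AlH (CH2Cl2, −78 °C) gives 15.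

Further compounds
F1 | step 7 | 9-[(3S)-3-hydroxy-3,7-dimethyloct-6-en-1-yl]-9-borabicyclo[3.3.1]nonane | CC(C)=CCC[C@](O)(C)CCB1C2CCCC1CCC2
F2 | step 7 | (3R)-1-(2-bromo-3-methylphenyl)-3,7-dimethyloct-6-en-3-ol | CC(C)=CCC[C@](O)(C)CCc1cccc(C)c1Br
F3 | step 7 | (2R)-2,8-dimethyl-2-(4-methylpent-3-en-1-yl)chroman | CC(C)=CCC[C@]1(C)CCc2cccc(C)c2O1
F4 | step 3 | (3R)-3,7-dimethyl-1-(triisopropylsilyloxy)oct-6-en-3-yl formate | CC(C)=CCC[C@](OC=O)(C)CCO[Si](C(C)C)(C(C)C)C(C)C
F5 | step 3 | {[(3R)-3-(2,2-dichlorovinyloxy)-3,7-dimethyloct-6-en-1-yl]oxy}triisopropylsilane | CC(C)=CCC[C@](OC=C(Cl)Cl)(C)CCO[Si](C(C)C)(C(C)C)C(C)C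
F6 | step 10 | 3-[(2S)-2,8-dimethyl-6-(triisopropylsilyloxy)chroman-2-yl]propanal | O=CCC[C@]1(C)CCc2cc(O[Si](C(C)C)(C(C)C)C(C)C)cc(C)c2O1
F7 | step 10 | ethyl (2E)-5-[(2R)-2,8-dimethyl-6-(triisopropylsilyloxy)chroman-2-yl]-2-methylpent-2-enoate | CCOC(=O)/C(C)=C/CC[C@]1(C)CCc2cc(O[Si](C(C)C)(C(C)C)C(C)C)cc(C)c2O1
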